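**Retrosynthetic overview**

1. The (E,E,E)-triene is made last, by an E-selective Wittig reaction between a C-15 aldehyde (from ozonolysis of a terminal vinyl group) and a (2E,4E)-hepta-2,4-dienyl tributylphosphonium ylide; this keeps the acid-sensitive triene out of the Lewis-acid step.
2. The 1,2-dioxane is cut at C-4–C-5 and at O-1–C-6 into methyl (S)-4-oxo-3-[(triethylsilyl)peroxy]pentanoate and 2-methyldodeca-1,11-diene. One TiCl4 operation forms the dioxane ring first and the γ-lactone ring second.
3. Enabling feature: in the dioxane ring the quaternary C-4 (methyl, lactone oxygen) is a masked methyl ketone bonded directly to the peroxide-bearing C-3, and C-5 (CH2) with the quaternary C-6 (methyl, chain, peroxide oxygen) is a masked 1,1-disubstituted alkene. A four-atom C-4–C-3–O–O unit and a two-atom C-5=C-6 unit can therefore be joined by Markovnikov carbonyl addition, followed by capture of the tertiary C-6 cation by the peroxide oxygen six atoms away.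
4. C-3 is set by L-proline-catalysed α-aminoxylation of methyl levulinate and inverted once when the peroxide is introduced. C-4 (chelation control) and C-6 (chair-like closure) are relayed from C-3 in the key step.
5. The diene comes from 2-methylallylmagnesium chloride and 9-bromonon-1-ene; the phosphonium salt comes from (2E,4E)-hepta-2,4-dienal.

Key step: step 6

Remark: locants used are C-1 (lactone carbonyl), C-2 (its CH2), C-3 (peroxide-bearing ring-fusion CH), C-4 (quaternary ring-fusion carbon), C-5 (dioxane CH2), C-6 (quaternary dioxane carbon), C-7 to C-22 (side chain), O-1 (on C-6) and O-2 (on C-3). Anhydrous ethereal H2O2 is assumed to be prepared from commercial aqueous H2O2 by extraction and drying.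

**Route**

Step 1
Reactants: 1 methyl levulinate (methyl 4-oxopentanoate)
Product: 2 methyl (R)-4-oxo-3-[(phenylamino)oxy]pentanoate
Conditions: 1 (3 equiv), L-proline (20 mol %), DMF, 0 °C, PhNO added slowly
Reagents that add atoms: nitrosobenzene, O=Nc1ccccc1
Why: Proline enamine catalysis (O-selective nitroso aldol, α-aminoxylation): the more substituted enamine of the methyl ketone attacks the nitroso oxygen in the hydrogen-bonded transition state that L-proline enforces, which should set C-3 as (R) with high enantioselectivity.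

Step 2
Reactants: 2 methyl (R)-4-oxo-3-[(phenylamino)oxy]pentanoate
Product: 3 methyl (R)-3-hydroxy-4-oxopentanoate
Conditions: CuSO4·5H2O (30 mol %), MeOH, 0 °C
Reagents that add atoms: none
Why: Copper-catalysed N–O cleavage of an α-aminoxy ketone under near-neutral conditions should release the α-hydroxy ketone without touching the C-3 stereocenter.

Step 3
Reactants: 3 methyl (R)-3-hydroxy-4-oxopentanoate
Product: 5 methyl (S)-3-hydroperoxy-4-oxopentanoate, via methyl (R)-4-oxo-3-(triflyloxy)pentanoate 4 (not isolated)
Conditions: Tf2O, 2,6-lutidine (1.1 equiv), CH2Cl2, −78 °C; then anhydrous H2O2 in Et2O (excess), solid NaHCO3, −78 → 0 °C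
Reagents that add atoms: hydrogen peroxide, OO
Why: O-Triflation followed by SN2 perhydrolysis of the sulfonate: the α-keto triflate is activated for bimolecular displacement and cannot ionise, so neutral H2O2 should replace triflate with inversion, turning (R)-C-3 into the (S)-hydroperoxide, while the buffered non-basic medium avoids elimination and Kornblum–DeLaMare loss.

Step 4
Reactants: 5 methyl (S)-3-hydroperoxy-4-oxopentanoate
Product: 6 methyl (S)-4-oxo-3-[(triethylsilyl)peroxy]pentanoate
Conditions: Et3SiOTf, 2,6-lutidine, CH2Cl2, −78 °C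
Reagents that add atoms: triethylsilyl trifluoromethanesulfonate, CC[Si](CC)(CC)OS(=O)(=O)C(F)(F)F
Why: O-Silylation of the hydroperoxide with a silyl triflate and a hindered pyridine at low temperature (standard protection as a triethylsilyl peroxide) leaves C-3 untouched and gives the peroxide in the form needed for cation capture.

Step 5
Reactants: 7 2-methylallylmagnesium chloride; 8 9-bromonon-1-ene
Product: 9 2-methyldodeca-1,11-diene
Conditions: Li2CuCl4 (3 mol %), THF, −10 °C → rt
Reagents that add atoms: none
Why: Copper-catalysed sp3–sp3 cross-coupling of an allylic Grignard reagent with a primary alkyl bromide; the 2-methylallyl unit is the same at both termini, so no regioisomer can arise and no stereocenter is formed.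

Step 6
Reactants: 6 methyl (S)-4-oxo-3-[(triethylsilyl)peroxy]pentanoate; 9 2-methyldodeca-1,11-diene
Product: 12 (3S,4aS,7aS)-3-(dec-9-en-1-yl)-3,4a-dimethyltetrahydrofuro[3,2-c][1,2]dioxin-6(3H)-one, via zwitterionic tertiary carbocation 10 (not isolated), via trichlorotitanium alkoxide 11 (not isolated)
Conditions: 6, TiCl4 (2.2 equiv), 2,6-di-tert-butyl-4-methylpyridine (0.3 equiv), CH2Cl2, −78 °C; then 9 (1.5 equiv), −78 → 0 °C; aq NaHCO3
Reagents that add atoms: none
Why: Proposed new method: TiCl4 should chelate the ketone oxygen and the proximal peroxide oxygen of 6, the CH2 terminus of the 1,1-disubstituted alkene of 9 then adds to the ketone carbon (Prins-type step) to give tertiary carbocation 10, the silylated distal peroxide oxygen captures this cation with loss of Et3SiCl, and the resulting titanium alkoxide 11 acylates itself with the cis-disposed methyl ester; the closest known reaction types are the TiCl4- or SnCl4-mediated (3+2) annulation of silylperoxy-substituted oxocarbenium ions with alkenes to 1,2-dioxolanes (same cation capture by an O–O–SiEt3 group) and chelation-controlled Lewis-acid additions of π-nucleophiles (allylsilanes, carbonyl-ene reactions of 1,1-disubstituted alkenes) to α-oxygenated ketones. The 1,2-dioxane closes by cation–oxygen collapse that is 6-endo with respect to the former alkene, so that the sequence is a stepwise (4+2) annulation, and the γ-lactone closes by 5-exo-trig acyl substitution. C-4 is controlled by C-3 through the Cram chelate (attack anti to the CH2CO2Me arm places the new C–O bond cis to that arm, the only arrangement that can lactonise), and C-6 by the chair-like closure within the titanium-bridged bicycle, in which the axial site syn to the O–Ti unit should take the methyl group and leave the long chain equatorial. The step needs Markovnikov regiochemistry (secured by the tertiary cation), reaction at the 1,1-disubstituted and not at the far less nucleophilic monosubstituted alkene, chelated and not open-chain facial attack (a C-4 epimer could not lactonise and would be separable), and peroxide capture faster than proton loss or chloride capture (secured by the six-membered proximity of the silyl peroxide and by re-ionisation of any tertiary chloride).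

Step 7
Reactants: 12 (3S,4aS,7aS)-3-(dec-9-en-1-yl)-3,4a-dimethyltetrahydrofuro[3,2-c][1,2]dioxin-6(3H)-one
Product: 13 9-[(3S,4aS,7aS)-3,4a-dimethyl-6-oxohexahydrofuro[3,2-c][1,2]dioxin-3-yl]nonanal
Conditions: O3, CH2Cl2, −78 °C; then Me2S, −78 °C → rt
Reagents that add atoms: ozone, [O-][O+]=O
Why: Ozonolysis with reductive work-up cleaves the only C=C bond to the aldehyde; dialkyl peroxides and lactones are inert to ozone and to Me2S, and no stereocenter is touched.

Step 8
Reactants: 14 (2E,4E)-hepta-2,4-dienal
Product: 15 (2E,4E)-hepta-2,4-dien-1-ol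
Conditions: NaBH4, MeOH, 0 °C
Reagents that add atoms: none
Why: 1,2-Reduction of the dienal by borohydride; the (E,E)-diene is not affected.

Step 9
Reactants: 15 (2E,4E)-hepta-2,4-dien-1-ol
Product: 16 (2E,4E)-1-bromohepta-2,4-diene
Conditions: PBr3, Et2O, 0 °C
Reagents that add atoms: phosphorus tribromide, BrP(Br)Br
Why: Bromination of the allylic alcohol with PBr3; the conjugated primary (2E,4E)-bromide is the thermodynamically favoured allylic isomer, and any transposed isomer would converge in step 10.

Step 10
Reactants: 16 (2E,4E)-1-bromohepta-2,4-diene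
Product: 17 tributyl[(2E,4E)-hepta-2,4-dien-1-yl]phosphonium bromide
Conditions: PBu3, MeCN, rt
Reagents that add atoms: tributylphosphine, CCCCP(CCCC)CCCC
Why: SN2 (or SN2′) quaternisation of the phosphine at the terminal carbon gives the conjugated dienyl phosphonium salt.

Step 11
Reactants: 13 9-[(3S,4aS,7aS)-3,4a-dimethyl-6-oxohexahydrofuro[3,2-c][1,2]dioxin-3-yl]nonanal; 17 tributyl[(2E,4E)-hepta-2,4-dien-1-yl]phosphonium bromide
Product: 19 (3S,4aS,7aS)-3-[(9E,11E,13E)-hexadeca-9,11,13-trien-1-yl]-3,4a-dimethyltetrahydrofuro[3,2-c][1,2]dioxin-6(3H)-one, via tributyl[(2E,4E)-hepta-2,4-dien-1-ylidene]phosphorane 18 (not isolated)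
Conditions: 17 (1.3 equiv), KOtBu (1.25 equiv), THF, 0 °C; then 13, −78 °C → rt
Reagents that add atoms: none
Why: Wittig olefination with a preformed allylic trialkylphosphonium ylide, a variant known for high E-selectivity with aliphatic aldehydes, should create the C-15=C-16 bond as E while the two E-alkenes of the ylide are retained; no free strong base is present, so the base-sensitive peroxy lactone should survive.

**Compound list**

1 | methyl levulinate | COC(=O)CCC(C)=O | starting material
2 | methyl (R)-4-oxo-3-[(phenylamino)oxy]pentanoate | COC(=O)C[C@H](C(C)=O)ONc1ccccc1 | intermediate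
3 | methyl (R)-3-hydroxy-4-oxopentanoate | COC(=O)C[C@H](C(C)=O)O | intermediate
4 | methyl (R)-4-oxo-3-(triflyloxy)pentanoate | COC(=O)C[C@H](C(C)=O)OS(=O)(=O)C(F)(F)F | intermediate (not isolated)
5 | methyl (S)-3-hydroperoxy-4-oxopentanoate | COC(=O)C[C@@H](C(C)=O)OO | intermediate
6 | methyl (S)-4-oxo-3-[(triethylsilyl)peroxy]pentanoate | COC(=O)C[C@@H](C(C)=O)OO[Si](CC)(CC)CC | intermediate
7 | 2-methylallylmagnesium chloride | C=C(C)C[Mg]Cl | starting material
8 | 9-bromonon-1-ene | C=CCCCCCCCBr | starting material
9 | 2-methyldodeca-1,11-diene | C=C(C)CCCCCCCCC=C | intermediate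
10 | zwitterionic tertiary carbocation (C-6 cation, C-4 oxygen on TiCl4, 3S,4S) | COC(=O)C[C@H](OO[Si](CC)(CC)CC)[C@@](C)(O[Ti-](Cl)(Cl)(Cl)Cl)C[C+](C)CCCCCCCCC=C | intermediate (not isolated)
11 | trichlorotitanium alkoxide of methyl 2-[(3S,4S,6S)-6-(dec-9-en-1-yl)-4-hydroxy-4,6-dimethyl-1,2-dioxan-3-yl]acetate | C=CCCCCCCCC[C@@]1(C)C[C@](C)(O[Ti](Cl)(Cl)Cl)[C@H](CC(=O)OC)OO1 | intermediate (not isolated)
12 | (3S,4aS,7aS)-3-(dec-9-en-1-yl)-3,4a-dimethyltetrahydrofuro[3,2-c][1,2]dioxin-6(3H)-one | C=CCCCCCCCC[C@@]1(C)C[C@]2(C)OC(=O)C[C@@H]2OO1 | intermediate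
13 | 9-[(3S,4aS,7aS)-3,4a-dimethyl-6-oxohexahydrofuro[3,2-c][1,2]dioxin-3-yl]nonanal | O=CCCCCCCCC[C@@]1(C)C[C@]2(C)OC(=O)C[C@@H]2OO1 | intermediate
14 | (2E,4E)-hepta-2,4-dienal | CC/C=C/C=C/C=O | starting material
15 | (2E,4E)-hepta-2,4-dien-1-ol | CC/C=C/C=C/CO | intermediate
16 | (2E,4E)-1-bromohepta-2,4-diene | CC/C=C/C=C/CBr | intermediate
17 | tributyl[(2E,4E)-hepta-2,4-dien-1-yl]phosphonium bromide | CC/C=C/C=C/C[P+](CCCC)(CCCC)CCCC.[Br-] | intermediate
18 | tributyl[(2E,4E)-hepta-2,4-dien-1-ylidene]phosphorane | CC/C=C/C=C/C=P(CCCC)(CCCC)CCCC | intermediate (not isolated)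
19 | (3S,4aS,7aS)-3-[(9E,11E,13E)-hexadeca-9,11,13-trien-1-yl]-3,4a-dimethyltetrahydrofuro[3,2-c][1,2]dioxin-6(3H)-one | CC/C=C/C=C/C=C/CCCCCCCC[C@@]1(C)C[C@]2(C)OC(=O)C[C@@H]2OO1 | target

**Step count**

Total steps: 11. Longest linear sequence: 7 steps (steps 1, 2, 3, 4, 6, 7, 11).

**Steps most likely to fail**

1. Step 6 (Proposed new method). What may go wrong:
- the tertiary cation may lose a proton (ene product) or pick up chloride before the peroxide closes;
- the ketone may react through an open-chain, non-chelated arrangement and give the C-4 epimer;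
- discrimination between methyl and chain in the chair-like closure may be low, so the C-6 epimer may form; this is the weakest point of stereocontrol in the route;
- the Lewis acid may trigger O–O heterolysis with acyl migration in the α-peroxy ketone.

Fallback (sets out from 9, uses 6, comes back at 12): the two bonds are made one after the other with known reactions. Diene 9 is metalated at the allylic methyl group (n-BuLi, TMEDA, hexane, rt) and silylated with Me3SiCl to give trimethyl(2-methylidenedodec-11-en-1-yl)silane F1. TiCl4-mediated, chelation-controlled Hosomi–Sakurai addition of F1 to ketone 6 (CH2Cl2, −78 °C) with lactonisation should give (4S,5S)-5-methyl-5-(2-methylidenedodec-11-en-1-yl)-4-[(triethylsilyl)peroxy]oxolan-2-one F2. HF·pyridine (THF, 0 °C) frees (4S,5S)-4-hydroperoxy-5-methyl-5-(2-methylidenedodec-11-en-1-yl)oxolan-2-one F3. 6-Exo cyclo-peroxymercuration with Hg(OAc)2 (CH2Cl2, 0 °C) gives [(3S,4aS,7aS)-3-(dec-9-en-1-yl)-4a-methyl-6-oxohexahydrofuro[3,2-c][1,2]dioxin-3-yl]methylmercury acetate F4, and NaBH4 demercuration returns 12. C-6 epimers, if both form, would be separated at 12.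

2. Step 3. What may go wrong: base- or acid-promoted elimination of triflate toward the conjugated keto enoate; enolisation of the α-keto triflate with loss of configuration; addition of H2O2 to the ketone followed by C–C cleavage of the α-hydroperoxy ketone.

Fallback (sets out from 1, comes back at 6): no displacement at C-3 is used. Methyl levulinate 1 is converted under equilibrating conditions (Et3SiCl, NaI, Et3N, MeCN) into methyl (Z)-4-[(triethylsilyl)oxy]pent-3-enoate F5. Photooxygenation (O2, tetraphenylporphyrin, hν, CH2Cl2, −20 °C) should give, by the silatropic ene reaction of singlet oxygen, racemic methyl 4-oxo-3-[(triethylsilyl)peroxy]pentanoate F6. The (S)-enantiomer 6 is then taken by preparative HPLC on a chiral stationary phase.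

3. Step 11. What may go wrong: incomplete E-selectivity at the new C-15=C-16 bond, and partial scrambling of the 2E geometry within the delocalised dienyl ylide.

Fallback (sets out from 13, comes back at 19): the polarity of the olefination is reversed so that the aldehyde partner carries the fixed (E,E)-geometry. NaBH4 (MeOH, 0 °C) reduces 13 to (3S,4aS,7aS)-3-(9-hydroxynonyl)-3,4a-dimethyltetrahydrofuro[3,2-c][1,2]dioxin-6(3H)-one F7. Mitsunobu thioetherification with 1-phenyl-1H-tetrazole-5-thiol (PPh3, DIAD, THF, 0 °C) gives (3S,4aS,7aS)-3,4a-dimethyl-3-{9-[(1-phenyl-1H-tetrazol-5-yl)sulfanyl]nonyl}tetrahydrofuro[3,2-c][1,2]dioxin-6(3H)-one F8. Oxidation with (NH4)6Mo7O24·4H2O and H2O2 (EtOH) gives (3S,4aS,7aS)-3,4a-dimethyl-3-{9-[(1-phenyl-1H-tetrazol-5-yl)sulfonyl]nonyl}tetrahydrofuro[3,2-c][1,2]dioxin-6(3H)-one F9. Julia–Kocienski olefination (KN(SiMe3)2, DME, −78 °C, then dienal 14) should give 19.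

**Further compounds**

F1 | step 6 | trimethyl(2-methylidenedodec-11-en-1-yl)silane | C=C(C[Si](C)(C)C)CCCCCCCCC=C
F2 | step 6 | (4S,5S)-5-methyl-5-(2-methylidenedodec-11-en-1-yl)-4-[(triethylsilyl)peroxy]oxolan-2-one | C=CCCCCCCCCC(=C)C[C@]1(C)OC(=O)C[C@@H]1OO[Si](CC)(CC)CC
F3 | step 6 | (4S,5S)-4-hydroperoxy-5-methyl-5-(2-methylidenedodec-11-en-1-yl)oxolan-2-one | C=CCCCCCCCCC(=C)C[C@]1(C)OC(=O)C[C@@H]1OO
F4 | step 6 | [(3S,4aS,7aS)-3-(dec-9-en-1-yl)-4a-methyl-6-oxohexahydrofuro[3,2-c][1,2]dioxin-3-yl]methylmercury acetate | C=CCCCCCCCC[C@@]1(C[Hg]OC(C)=O)C[C@]2(C)OC(=O)C[C@@H]2OO1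
F5 | step 3 | methyl (Z)-4-[(triethylsilyl)oxy]pent-3-enoate | COC(=O)C/C=C(/C)O[Si](CC)(CC)CC
F6 | step 3 | racemic methyl 4-oxo-3-[(triethylsilyl)peroxy]pentanoate | COC(=O)CC(C(C)=O)OO[Si](CC)(CC)CC
F7 | step 11 | (3S,4aS,7aS)-3-(9-hydroxynonyl)-3,4a-dimethyltetrahydrofuro[3,2-c][1,2]dioxin-6(3H)-one | OCCCCCCCCC[C@@]1(C)C[C@]2(C)OC(=O)C[C@@H]2OO1
F8 | step 11 | (3S,4aS,7aS)-3,4a-dimethyl-3-{9-[(1-phenyl-1H-tetrazol-5-yl)sulfanyl]nonyl}tetrahydrofuro[3,2-c][1,2]dioxin-6(3H)-one | c1ccccc1-n1nnnc1SCCCCCCCCC[C@@]3(C)C[C@]4(C)OC(=O)C[C@@H]4OO3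
F9 | step 11 | (3S,4aS,7aS)-3,4a-dimethyl-3-{9-[(1-phenyl-1H-tetrazol-5-yl)sulfonyl]nonyl}tetrahydrofuro[3,2-c][1,2]dioxin-6(3H)-one | c1ccccc1-n1nnnc1S(=O)(=O)CCCCCCCCC[C@@]3(C)C[C@]4(C)OC(=O)C[C@@H]4OO3
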